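**Strategy.** The butenolide ring (O1, C2 lactone carbonyl, C3 enol carbon, C4 aryl carbon, quaternary C5) is cut into three pieces: the ketone of a chromanyl pyruvate ester, which supplies C5–O1 with the methyl ester and the benzylic arm already in place, the two alkyne carbons of an aryl silyl acetylene (C4 and C3), and carbon monoxide (C2). One ruthenium-catalysed carbonylative [2+2+1] cyclocoupling forms C4–C5, C2–C3 and O1–C2, closes the ring and creates the C5 stereocentre, with silicon on C3 as the masked enol oxygen. The precursor is methyl 3-[(S)-3-(benzyloxy)-2,2-dimethylchroman-6-yl]-2-oxopropanoate; both hydroxyl groups travel as benzyl ethers, so one hydrogenolysis ends the route.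

Key step: step 8

Remark: the target is (S) at the chroman carbinol carbon and (R) at C5 of the butenolide (numbered O1, C2 lactone carbonyl, C3, C4, C5); nitrile 1, phosphonate 8, alkyne 12 and silyl chloride 13 are taken as purchasable (8 is otherwise one O-silylation from methyl 2-(dimethoxyphosphoryl)-2-hydroxyacetate).

**Step 1**
Reactants: 1 2,2-dimethyl-2H-chromene-6-carbonitrile
Product: 2 (1aS,7bS)-2,2-dimethyl-1a,7b-dihydro-2H-oxireno[2,3-c]chromene-6-carbonitrile, the (3S,4S) epoxide in chroman numbering
Conditions: (S,S)-N,N'-bis(3,5-di-tert-butylsalicylidene)-1,2-cyclohexanediaminomanganese chloride [(S,S)-(salen)MnCl, trivalent manganese] (cat.), NaOCl (aq., pH 11.3), 4-phenylpyridine N-oxide (cat.), CH2Cl2, 0 °C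
Reagents that add atoms: sodium hypochlorite, [Na+].[O-]Cl
Why: Jacobsen–Katsuki epoxidation, for which a 2,2-dimethylchromene with an electron-poor benzo ring is a classic substrate class; the (S,S) catalyst should deliver oxygen to the face that gives the (3S,4S) epoxide, which fixes the later carbinol carbon as (S).

**Step 2**
Reactants: 2 (3S,4S) epoxide
Product: 3 (3S)-3-hydroxy-2,2-dimethylchroman-6-carbonitrile
Conditions: H2 (1 atm), Pd/C, EtOAc, rt
Reagents that add atoms: none
Why: Hydrogenolysis of a benzylic epoxide on palladium cleaves only the benzylic C4–O bond, so C3 keeps its oxygen and its (S) configuration, while an aryl nitrile is reduced far more slowly under these neutral, low-pressure conditions.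

**Step 3**
Reactants: 3 (3S)-3-hydroxy-2,2-dimethylchroman-6-carbonitrile
Product: 5 (3S)-3-(benzyloxy)-2,2-dimethylchroman-6-carbonitrile, via sodium alkoxide 4 (not isolated)
Conditions: NaH, THF–DMF, 0 °C; then BnBr, Bu4NI (cat.), rt
Reagents that add atoms: benzyl bromide, BrCc1ccccc1
Why: Williamson ether synthesis on the sodium alkoxide; the benzyl ether is chosen because it survives hydride, base, fluoride and hot carbon monoxide and leaves together with the phenol benzyl ether in the last step.

**Step 4**
Reactants: 5 (3S)-3-(benzyloxy)-2,2-dimethylchroman-6-carbonitrile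
Product: 7 (3S)-3-(benzyloxy)-2,2-dimethylchroman-6-carbaldehyde, via N-diisobutylalumino aldimine 6 (not isolated)
Conditions: iBu2AlH, CH2Cl2, −78 °C; then 1 M HCl (aq.), 0 °C
Reagents that add atoms: water, O
Why: Partial reduction of the nitrile with iBu2AlH stops at the N-alumino aldimine, which is hydrolysed to the aldehyde on acidic work-up (nitrile-to-aldehyde reduction).

**Step 5**
Reactants: 7 (3S)-3-(benzyloxy)-2,2-dimethylchroman-6-carbaldehyde; 8 methyl 2-[(tert-butyldimethylsilyl)oxy]-2-(dimethoxyphosphoryl)acetate
Product: 10 methyl 3-[(3S)-3-(benzyloxy)-2,2-dimethylchroman-6-yl]-2-[(tert-butyldimethylsilyl)oxy]prop-2-enoate (E/Z mixture), via lithiated phosphonate 9 (not isolated)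
Conditions: 8, LiN(SiMe3)2, THF, −78 °C; then 7, −78 °C to rt
Reagents that add atoms: none
Why: Horner–Wadsworth–Emmons olefination with an α-silyloxy phosphonate turns the aldehyde directly into the silyl enol ether of the homologous α-keto ester; the alkene geometry is of no consequence.

**Step 6**
Reactants: 10 silyl enol ether
Product: 11 methyl 3-[(3S)-3-(benzyloxy)-2,2-dimethylchroman-6-yl]-2-oxopropanoate (in equilibrium with its enol)
Conditions: CsF, AcOH, MeCN, 0 °C
Reagents that add atoms: none
Why: Fluoride cleaves the labile O–Si bond of the silyl enol ether and acetic acid protonates the enolate at once, so the enolisable α-keto ester is released without the free base that would set off its aldol self-condensation.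

**Step 7**
Reactants: 12 1-(benzyloxy)-4-ethynylbenzene; 13 benzylchlorodimethylsilane
Product: 15 benzyl{[4-(benzyloxy)phenyl]ethynyl}dimethylsilane, via lithium acetylide 14 (not isolated)
Conditions: n-BuLi, THF, −78 °C; then 13, −78 °C to rt
Reagents that add atoms: none
Why: Deprotonation of the terminal alkyne and C-silylation of the lithium acetylide by substitution at silicon; the benzyldimethylsilyl group is thermally robust yet can be oxidised later after fluoride activation.

**Step 8**
Reactants: 11 methyl 3-[(3S)-3-(benzyloxy)-2,2-dimethylchroman-6-yl]-2-oxopropanoate; 15 benzyl{[4-(benzyloxy)phenyl]ethynyl}dimethylsilane; 16 carbon monoxide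
Product: 17 methyl (2R)-4-[benzyl(dimethyl)silyl]-2-{[(3S)-3-(benzyloxy)-2,2-dimethylchroman-6-yl]methyl}-3-[4-(benzyloxy)phenyl]-5-oxo-2,5-dihydrofuran-2-carboxylate (butenolide numbering: silicon on C3, aryl on C4, 5R), isolated from its C5 epimer
Conditions: Ru3(CO)12 (5 mol %), 2-(diphenylphosphino)-2'-methoxy-1,1'-binaphthyl (15 mol %) of the enantiomeric series that gives 5R, CO (5 atm), toluene, 160 °C; then preparative HPLC on a cellulose tris(3,5-dimethylphenylcarbamate) phase
Reagents that add atoms: none
Why: Proposed new method: the α-keto ester (reacting through its keto tautomer, which is replenished from the enol at this temperature) chelates zerovalent ruthenium through both carbonyl oxygens and undergoes oxidative cyclisation with the alkyne to an oxaruthenacyclopentene of divalent ruthenium (C4–C5), carbon monoxide inserts into the Ru–C3 bond (C2–C3), and C–O reductive elimination from the resulting six-membered acyl ruthenacycle forms O1–C2. The closest known reaction type is the Ru3(CO)12-catalysed intermolecular [2+2+1] cyclocoupling (hetero-Pauson–Khand reaction) of α-keto esters with simple alkynes or alkenes and carbon monoxide, which is racemic and has not been run with aryl silyl alkynes. The one ring formed, the butenolide, is therefore closed by reductive elimination within a [2+2+1] cycloaddition and not by a polar cyclisation. The step needs regioselectivity (aryl on C4, silicon on C3), which the substrate secures because the bulky silyl group, which also stabilises a metal–carbon bond, takes the position next to ruthenium and leaves the aryl-bearing carbon to bond to the ketone carbon; it also needs chemoselectivity for the ketone, which the chelating ester on C5 provides. The new stereocentre C5 is created in the oxidative cyclisation; the chroman centre is too remote to bias it, so the only controlling element is the chiral phosphine on ruthenium, whose influence is unproven and whose configuration is to be chosen by the first experiment. Whatever selectivity is missing is made good by separating the two C5 epimers, which are diastereomers, and the (5R) assignment is to be secured by carrying both through to the end and comparing with the natural product.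

**Step 9**
Reactants: 17 3-silyl butenolide
Product: 19 methyl (2R)-2-{[(3S)-3-(benzyloxy)-2,2-dimethylchroman-6-yl]methyl}-3-[4-(benzyloxy)phenyl]-4-hydroxy-5-oxo-2,5-dihydrofuran-2-carboxylate, via butenolide silanol 18 (not isolated)
Conditions: Bu4NF, THF, 0 °C; then H2O2 (30 % aq.), KHCO3, MeOH, 0 °C to rt
Reagents that add atoms: hydrogen peroxide, OO
Why: Tamao–Fleming oxidation: fluoride expels the benzyl group from silicon to leave a silanol, peroxide then moves the alkenyl carbon C3 from silicon to oxygen, and hydrolysis gives the enol, the stable tautomer of the α-keto lactone because it is conjugated with the C4 aryl group; the quaternary C5 cannot epimerise.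

**Step 10**
Reactants: 19 enol bis(benzyl ether)
Product: 20 butyrolactone V, methyl (2R)-4-hydroxy-2-{[(3S)-3-hydroxy-2,2-dimethylchroman-6-yl]methyl}-3-(4-hydroxyphenyl)-5-oxo-2,5-dihydrofuran-2-carboxylate
Conditions: H2 (1 atm), Pd(OH)2/C, EtOAc–MeOH, rt
Reagents that add atoms: none
Why: Catalytic hydrogenolysis removes the aryl and the secondary alkyl benzyl ether in one operation, and the tetrasubstituted, hindered enol double bond of the butenolide is expected to resist hydrogenation.

**Compound list**

1 | 2,2-dimethyl-2H-chromene-6-carbonitrile | N#Cc1ccc2c(c1)C=CC(C)(C)O2 | starting material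
2 | (1aS,7bS)-2,2-dimethyl-1a,7b-dihydro-2H-oxireno[2,3-c]chromene-6-carbonitrile | N#Cc1ccc2c(c1)[C@@H]1O[C@@H]1C(C)(C)O2 | intermediate
3 | (3S)-3-hydroxy-2,2-dimethylchroman-6-carbonitrile | N#Cc1ccc2c(c1)C[C@H](O)C(C)(C)O2 | intermediate
4 | sodium (3S)-6-cyano-2,2-dimethylchroman-3-olate | N#Cc1ccc2c(c1)C[C@H]([O-])C(C)(C)O2.[Na+] | intermediate
5 | (3S)-3-(benzyloxy)-2,2-dimethylchroman-6-carbonitrile | N#Cc1ccc2c(c1)C[C@H](OCc1ccccc1)C(C)(C)O2 | intermediate
6 | N-(diisobutylalumino) aldimine of aldehyde 7 | CC(C)C[Al](CC(C)C)N=Cc1ccc2c(c1)C[C@H](OCc1ccccc1)C(C)(C)O2 | intermediate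
7 | (3S)-3-(benzyloxy)-2,2-dimethylchroman-6-carbaldehyde | O=Cc1ccc2c(c1)C[C@H](OCc1ccccc1)C(C)(C)O2 | intermediate
8 | methyl 2-[(tert-butyldimethylsilyl)oxy]-2-(dimethoxyphosphoryl)acetate | COC(=O)C(O[Si](C)(C)C(C)(C)C)P(=O)(OC)OC | starting material
9 | lithium salt of the carbanion of 8 | [Li+].COC(=O)[C-](O[Si](C)(C)C(C)(C)C)P(=O)(OC)OC | intermediate
10 | methyl 3-[(3S)-3-(benzyloxy)-2,2-dimethylchroman-6-yl]-2-[(tert-butyldimethylsilyl)oxy]prop-2-enoate (E/Z mixture) | COC(=O)C(O[Si](C)(C)C(C)(C)C)=Cc1ccc2c(c1)C[C@H](OCc1ccccc1)C(C)(C)O2 | intermediate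
11 | methyl 3-[(3S)-3-(benzyloxy)-2,2-dimethylchroman-6-yl]-2-oxopropanoate | COC(=O)C(=O)Cc1ccc2c(c1)C[C@H](OCc1ccccc1)C(C)(C)O2 | intermediate
12 | 1-(benzyloxy)-4-ethynylbenzene | C#Cc1ccc(OCc2ccccc2)cc1 | starting material
13 | benzylchlorodimethylsilane | C[Si](C)(Cl)Cc1ccccc1 | starting material
14 | lithium [4-(benzyloxy)phenyl]acetylide | [Li+].[C-]#Cc1ccc(OCc2ccccc2)cc1 | intermediate
15 | benzyl{[4-(benzyloxy)phenyl]ethynyl}dimethylsilane | C[Si](C)(Cc1ccccc1)C#Cc1ccc(OCc2ccccc2)cc1 | intermediate
16 | carbon monoxide | [C-]#[O+] | starting material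
17 | methyl (2R)-4-[benzyl(dimethyl)silyl]-2-{[(3S)-3-(benzyloxy)-2,2-dimethylchroman-6-yl]methyl}-3-[4-(benzyloxy)phenyl]-5-oxo-2,5-dihydrofuran-2-carboxylate | COC(=O)[C@]1(Cc2ccc3c(c2)C[C@H](OCc2ccccc2)C(C)(C)O3)OC(=O)C([Si](C)(C)Cc2ccccc2)=C1c1ccc(OCc2ccccc2)cc1 | intermediate
18 | methyl (2R)-2-{[(3S)-3-(benzyloxy)-2,2-dimethylchroman-6-yl]methyl}-3-[4-(benzyloxy)phenyl]-4-[hydroxy(dimethyl)silyl]-5-oxo-2,5-dihydrofuran-2-carboxylate | COC(=O)[C@]1(Cc2ccc3c(c2)C[C@H](OCc2ccccc2)C(C)(C)O3)OC(=O)C([Si](C)(C)O)=C1c1ccc(OCc2ccccc2)cc1 | intermediate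
19 | methyl (2R)-2-{[(3S)-3-(benzyloxy)-2,2-dimethylchroman-6-yl]methyl}-3-[4-(benzyloxy)phenyl]-4-hydroxy-5-oxo-2,5-dihydrofuran-2-carboxylate | COC(=O)[C@]1(Cc2ccc3c(c2)C[C@H](OCc2ccccc2)C(C)(C)O3)OC(=O)C(O)=C1c1ccc(OCc2ccccc2)cc1 | intermediate
20 | butyrolactone V, methyl (2R)-4-hydroxy-2-{[(3S)-3-hydroxy-2,2-dimethylchroman-6-yl]methyl}-3-(4-hydroxyphenyl)-5-oxo-2,5-dihydrofuran-2-carboxylate | COC(=O)[C@]1(Cc2ccc3c(c2)C[C@H](O)C(C)(C)O3)OC(=O)C(O)=C1c1ccc(O)cc1 | target

**Step count.** Total: 10 steps. Longest linear sequence: 9 steps (steps 1 to 6, then 8, 9 and 10); the alkyne arm is one step (step 7).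

**Steps most likely to fail**

1. Step 8 (Proposed new method). The hindered ketone, largely held as its enol, may not enter the oxidative cyclisation before the alkyne is consumed in other ways. The alkyne may also insert with the reverse orientation, and the ligand may give no facial preference at C5. The fallback is a polar construction of the same ring by known chemistry; it sets out from 11 and comes back at 19, bypassing steps 8 and 9. 4-(Benzyloxy)benzaldehyde (O=Cc1ccc(OCc2ccccc2)cc1) is olefinated with 9 as in step 5 to give methyl 3-[4-(benzyloxy)phenyl]-2-[(tert-butyldimethylsilyl)oxy]prop-2-enoate F1. A Mukaiyama aldol addition of this enol silane to the ketone of 11, activated by chelation to TiCl4 (CH2Cl2, −78 °C), forms C4–C5 and gives dimethyl 2-{[(3S)-3-(benzyloxy)-2,2-dimethylchroman-6-yl]methyl}-3-[4-(benzyloxy)phenyl]-2-hydroxy-4-oxopentanedioate F2. Its tertiary hydroxyl closes onto the keto ester terminus with loss of methanol (on work-up or with a trace of acid), and the α-keto lactone enolises to 19. This aldol–lactonisation is the classical way to 3-hydroxy-4-aryl butenolides. It is not selective at C5, so the epimers would be separated at 19 by the same HPLC method, and step 10 follows.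

2. Step 9. Fluoride may cause protodesilylation at C3 instead of preparing silicon for the carbon-to-oxygen shift, or basic peroxide may open the lactone. The fallback sets out from 17 and comes back at 19. Protodesilylation is made the intended reaction (Bu4NF, wet THF) and gives methyl (2R)-2-{[(3S)-3-(benzyloxy)-2,2-dimethylchroman-6-yl]methyl}-3-[4-(benzyloxy)phenyl]-5-oxo-2,5-dihydrofuran-2-carboxylate F3. Dihydroxylation of the C3=C4 bond (OsO4 cat., N-methylmorpholine N-oxide, acetone–water) gives methyl (2R)-2-{[(3S)-3-(benzyloxy)-2,2-dimethylchroman-6-yl]methyl}-3-[4-(benzyloxy)phenyl]-3,4-dihydroxy-5-oxooxolane-2-carboxylate F4, a cis-diol whose two new centres need not be controlled. Acid-catalysed dehydration (TsOH cat., toluene, 60 °C) ionises the tertiary benzylic C4 hydroxyl, which the 4-benzyloxyphenyl group stabilises, and loss of the C3 proton gives enol 19. This is the same dehydration that converts 3-aryl-2,3-dihydroxy esters into arylpyruvates.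

3. Step 6. Once set free, the enolisable keto ester may undergo aldol self-condensation in the fluoride medium or oxidative cleavage through its enol on handling. The fallback sets out from 7 and comes back at 11, replacing steps 5 and 6. Horner–Wadsworth–Emmons olefination of 7 with methyl 2-[(tert-butoxycarbonyl)amino]-2-(dimethoxyphosphoryl)acetate (COC(=O)C(NC(=O)OC(C)(C)C)P(=O)(OC)OC) and DBU in CH2Cl2 gives methyl (2Z)-3-[(3S)-3-(benzyloxy)-2,2-dimethylchroman-6-yl]-2-[(tert-butoxycarbonyl)amino]prop-2-enoate F5. CF3CO2H in CH2Cl2 removes the carbamate, and aqueous work-up hydrolyses the enamine–imine to 11. The release is acidic throughout, so the aldol condensation should not run, and 11 would be used at once in step 8.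

**Further compounds**

F1 | step 8 | methyl 3-[4-(benzyloxy)phenyl]-2-[(tert-butyldimethylsilyl)oxy]prop-2-enoate | COC(=O)C(O[Si](C)(C)C(C)(C)C)=Cc1ccc(OCc2ccccc2)cc1
F2 | step 8 | dimethyl 2-{[(3S)-3-(benzyloxy)-2,2-dimethylchroman-6-yl]methyl}-3-[4-(benzyloxy)phenyl]-2-hydroxy-4-oxopentanedioate | COC(=O)C(=O)C(c1ccc(OCc2ccccc2)cc1)C(O)(Cc1ccc2c(c1)C[C@H](OCc1ccccc1)C(C)(C)O2)C(=O)OC
F3 | step 9 | methyl (2R)-2-{[(3S)-3-(benzyloxy)-2,2-dimethylchroman-6-yl]methyl}-3-[4-(benzyloxy)phenyl]-5-oxo-2,5-dihydrofuran-2-carboxylate | COC(=O)[C@]1(Cc2ccc3c(c2)C[C@H](OCc2ccccc2)C(C)(C)O3)OC(=O)C=C1c1ccc(OCc2ccccc2)cc1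
F4 | step 9 | methyl (2R)-2-{[(3S)-3-(benzyloxy)-2,2-dimethylchroman-6-yl]methyl}-3-[4-(benzyloxy)phenyl]-3,4-dihydroxy-5-oxooxolane-2-carboxylate | COC(=O)[C@]1(Cc2ccc3c(c2)C[C@H](OCc2ccccc2)C(C)(C)O3)OC(=O)C(O)C1(O)c1ccc(OCc2ccccc2)cc1
F5 | step 6 | methyl (2Z)-3-[(3S)-3-(benzyloxy)-2,2-dimethylchroman-6-yl]-2-[(tert-butoxycarbonyl)amino]prop-2-enoate | COC(=O)/C(NC(=O)OC(C)(C)C)=C/c1ccc2c(c1)C[C@H](OCc1ccccc1)C(C)(C)O2
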